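**Plan**
- Retrosynthesis: the four MOM ethers are cut last. Ring C is then cut at O1–C8a and C4–C4a in one operation, giving a ring A aryne (C4a≡C8a) and an (S)-3-aryl-3-oxidopropanoic N-methoxy-N-methylamide. Ring A is further cut at C8–C1' (aryl–allyl) and at C4a–Si.
- Forward, ring A: a 5-methoxyresorcinol carbamate is ortho-metalated twice, first for silicon at the carbon between carbamate and OMOM, then for the preformed Z-allyl chain between carbamate and OMe; the carbamate then becomes the triflate.
- Forward, other fragments: the Z-allylic bromide comes from propargyl alcohol; ring B with C2–C3–C4 comes from 3',4'-dihydroxyacetophenone as a β-hydroxy amide. Ring C closes in the aryne annulation, and global MOM removal ends the route.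
- Enabling feature: C8a and C4a are neighbouring carbons of ring A carrying O1 and the C4 carbonyl carbon, the ortho heteroatom/acyl pattern left by nucleophile-then-electrophile addition across an aryne. The C5 oxygen beside C4a polarises the C4a≡C8a bond so that oxygen adds at C8a and the carbanion forms at C4a.
- Stereochemistry: C2 (S) comes from asymmetric transfer hydrogenation of a β-keto ester and is carried untouched through ring closure. The Z alkene comes from anti-carbomagnesiation of propargyl alcohol (cyclic magnesium alkoxide) and is retained through exchange, bromination and allylic substitution.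

Key step: step 14

Remark: flavanone numbering is used (O1, C2, C3, C4, C4a, C5 to C8, C8a; side chain C1' to C4'); the SMILES is read as (2S) at C2 and Z at the side-chain alkene.

**Step 1**
Reactants: 1 5-methoxybenzene-1,3-diol
Product: 2 3-methoxy-5-(methoxymethoxy)phenol
Conditions: NaH (1.0 equiv), DMF, 0 °C; MOMCl (1.0 equiv), 0 °C → rt
Reagents that add atoms: chloromethyl methyl ether, COCCl
Why: Williamson-type O-alkylation of the monosodium salt of a symmetric resorcinol; the two hydroxyls are equivalent, so monoprotection is statistical and the mono-ether is separated from recovered diol and bis-ether, which are recycled.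

**Step 2**
Reactants: 2 3-methoxy-5-(methoxymethoxy)phenol
Product: 3 3-methoxy-5-(methoxymethoxy)phenyl N-(propan-2-yl)carbamate
Conditions: i-PrNCO, Et3N (cat.), CH2Cl2, rt
Reagents that add atoms: isopropyl isocyanate, CC(C)N=C=O
Why: amine-catalysed addition of the phenol to the isocyanate (carbamoylation) gives the N-monosubstituted O-aryl carbamate, which serves as ortho-directing group now and as the latent triflate oxygen later.

**Step 3**
Reactants: 3 3-methoxy-5-(methoxymethoxy)phenyl N-(propan-2-yl)carbamate
Product: 7 5-methoxy-3-(methoxymethoxy)-2-(trimethylsilyl)phenyl N-(propan-2-yl)carbamate, via N-silyl carbamate 4 (not isolated), via aryllithium 5 (not isolated), via N-silyl silylarene 6 (not isolated)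
Conditions: TMSOTf (1.1 equiv), TMEDA, Et2O, 0 °C → rt; n-BuLi (2.2 equiv), TMEDA, −78 °C; TMSCl, −78 °C → rt; MeOH, H2O
Reagents that add atoms: chlorotrimethylsilane, C[Si](C)(C)Cl
Why: directed ortho-metalation of the in situ N-trimethylsilylated O-aryl carbamate, whose N–Si group blocks N–H deprotonation and isocyanate loss during a sequence run entirely at −78 °C and then falls off on neutral methanolysis that spares the aryl MOM ether: of the two carbamate-flanked ring hydrogens, the one that also lies beside the chelating OMOM group should be removed preferentially (OMOM co-directs better than OMe), and the aryllithium is trapped by the chlorosilane.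

**Step 4**
Reactants: 8 prop-2-yn-1-ol
Product: 10 (2Z)-3-iodo-2-methylprop-2-en-1-ol, via magnesacycle 9 (not isolated)
Conditions: MeMgBr (2.5 equiv), CuI (copper monoiodide, 10 mol %), THF, −10 °C → rt; I2, −10 °C
Reagents that add atoms: methylmagnesium bromide, C[Mg]Br; iodine, II
Why: copper-catalysed anti-carbomagnesiation of the propargylic magnesium alkoxide puts methyl on C2 and magnesium on C3 inside a five-membered chelate ring (magnesium cis to the CH2O arm), and iodinolysis with retention gives the Z iodide.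

**Step 5**
Reactants: 10 (2Z)-3-iodo-2-methylprop-2-en-1-ol
Product: 11 (1Z)-1-iodo-3-(methoxymethoxy)-2-methylprop-1-ene
Conditions: NaH, THF, 0 °C; MOMCl, 0 °C → rt
Reagents that add atoms: chloromethyl methyl ether, COCCl
Why: Williamson O-alkylation of the sodium alkoxide with the chloromethyl ether; the vinyl iodide has no β-hydrogen placed for elimination.

**Step 6**
Reactants: 11 (1Z)-1-iodo-3-(methoxymethoxy)-2-methylprop-1-ene
Product: 13 (2Z)-4-(methoxymethoxy)-3-methylbut-2-en-1-ol, via vinyllithium 12 (not isolated)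
Conditions: t-BuLi (2.1 equiv), Et2O, −78 °C; (CH2O)n, −78 °C → rt; H2O
Reagents that add atoms: formaldehyde (as paraformaldehyde), C=O
Why: iodine–lithium exchange proceeds with retention of alkene geometry (the vinyllithium is held by the MOM oxygens, and an acetal cannot undergo the oxygen-to-carbon migration open to a silyl ether), and addition to formaldehyde installs C1' as a hydroxymethyl group.

**Step 7**
Reactants: 13 (2Z)-4-(methoxymethoxy)-3-methylbut-2-en-1-ol
Product: 14 (2Z)-1-bromo-4-(methoxymethoxy)-3-methylbut-2-ene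
Conditions: CBr4, PPh3, CH2Cl2, 0 °C
Reagents that add atoms: carbon tetrabromide, BrC(Br)(Br)Br
Why: Appel reaction: bromide displaces the oxyphosphonium group by SN2 at the primary allylic carbon under neutral conditions, without allylic transposition or loss of the Z geometry; 14 is used at once.

**Step 8**
Reactants: 7 5-methoxy-3-(methoxymethoxy)-2-(trimethylsilyl)phenyl N-(propan-2-yl)carbamate; 14 (2Z)-1-bromo-4-(methoxymethoxy)-3-methylbut-2-ene
Product: 18 3-methoxy-5-(methoxymethoxy)-2-[(2Z)-4-(methoxymethoxy)-3-methylbut-2-en-1-yl]-6-(trimethylsilyl)phenyl N-(propan-2-yl)carbamate, via N-silyl silylarene 15 (not isolated), via aryllithium 16 (not isolated), via N-silyl allylarene 17 (not isolated)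
Conditions: TBSOTf (1.1 equiv), TMEDA, Et2O, 0 °C → rt; n-BuLi (2.2 equiv), TMEDA, −78 °C; CuBr·SMe2 (20 mol %), then 14, −78 → 0 °C; MeOH, H2O
Reagents that add atoms: none
Why: second directed ortho-metalation at the only remaining ring hydrogen beside the carbamate (between carbamate and OMe; silicon was placed first so that no benzylic-allylic hydrogen is present during lithiation), here under the sturdier N-tert-butyldimethylsilyl protection because the mixture is warmed to 0 °C, followed by copper-catalysed SN2 allylic substitution at the primary carbon of 14 (the γ-carbon is fully substituted, which disfavours SN2') with retention of the Z alkene and methanolysis of the N–Si bond on work-up.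

**Step 9**
Reactants: 18 3-methoxy-5-(methoxymethoxy)-2-[(2Z)-4-(methoxymethoxy)-3-methylbut-2-en-1-yl]-6-(trimethylsilyl)phenyl N-(propan-2-yl)carbamate
Product: 20 3-methoxy-5-(methoxymethoxy)-2-[(2Z)-4-(methoxymethoxy)-3-methylbut-2-en-1-yl]-6-(trimethylsilyl)phenyl trifluoromethanesulfonate, via phenol 19 (not isolated)
Conditions: Et2NH, DBU, MeCN, 40 °C; then PhNTf2, rt → 40 °C
Reagents that add atoms: N-phenylbis(trifluoromethanesulfonimide), O=S(=O)(N(c1ccccc1)S(=O)(=O)C(F)(F)F)C(F)(F)F
Why: E1cB cleavage of the N-monosubstituted carbamate (the isocyanate is trapped by diethylamine as a urea) releases the hindered phenoxide, which is sulfonylated in the same flask to give the o-silylaryl triflate, a fluoride-triggered aryne precursor.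

**Step 10**
Reactants: 21 1-(3,4-dihydroxyphenyl)ethan-1-one
Product: 22 1-[3,4-bis(methoxymethoxy)phenyl]ethan-1-one
Conditions: NaH (2.4 equiv), DMF, 0 °C; MOMCl (2.4 equiv), 0 °C → rt
Reagents that add atoms: chloromethyl methyl ether, COCCl
Why: Williamson O-alkylation of the catechol disodium salt protects both phenols as acetals that tolerate base, organometallics and fluoride.

**Step 11**
Reactants: 22 1-[3,4-bis(methoxymethoxy)phenyl]ethan-1-one
Product: 23 methyl 3-[3,4-bis(methoxymethoxy)phenyl]-3-oxopropanoate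
Conditions: NaH (2.5 equiv), (MeO)2CO, THF, reflux; AcOH
Reagents that add atoms: dimethyl carbonate, COC(=O)OC
Why: crossed Claisen condensation of the methyl ketone enolate with dimethyl carbonate, driven by irreversible deprotonation of the β-keto ester product.

**Step 12**
Reactants: 23 methyl 3-[3,4-bis(methoxymethoxy)phenyl]-3-oxopropanoate
Product: 24 methyl (3S)-3-[3,4-bis(methoxymethoxy)phenyl]-3-hydroxypropanoate
Conditions: RuCl[(S,S)-TsDPEN](p-cymene) (1 mol %), HCO2H/Et3N (5:2), 30 °C
Reagents that add atoms: none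
Why: Noyori asymmetric transfer hydrogenation: the (S,S)-configured catalyst differentiates the aryl and CH2CO2Me flanks as it does aryl and methyl in aryl methyl ketones (CH/π contact of the aryl ring with the η6-arene) and should deliver hydride to the face that gives the (S)-carbinol, which becomes C2.

**Step 13**
Reactants: 24 methyl (3S)-3-[3,4-bis(methoxymethoxy)phenyl]-3-hydroxypropanoate
Product: 25 (3S)-3-[3,4-bis(methoxymethoxy)phenyl]-3-hydroxy-N-methoxy-N-methylpropanamide
Conditions: MeNHOMe·HCl, i-PrMgCl, THF, −20 → 0 °C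
Reagents that add atoms: N,O-dimethylhydroxylamine hydrochloride, CNOC.Cl
Why: Weinreb amide formation by aminolysis of the ester with the chloromagnesium amide of N,O-dimethylhydroxylamine; the carbinol is masked as its magnesium alkoxide and the stereocentre is not involved.

**Step 14**
Reactants: 20 3-methoxy-5-(methoxymethoxy)-2-[(2Z)-4-(methoxymethoxy)-3-methylbut-2-en-1-yl]-6-(trimethylsilyl)phenyl trifluoromethanesulfonate; 25 (3S)-3-[3,4-bis(methoxymethoxy)phenyl]-3-hydroxy-N-methoxy-N-methylpropanamide
Product: 30 (2S)-2-[3,4-bis(methoxymethoxy)phenyl]-7-methoxy-5-(methoxymethoxy)-8-[(2Z)-4-(methoxymethoxy)-3-methylbut-2-en-1-yl]-2,3-dihydro-4H-chromen-4-one, via sodium alkoxide 26 (not isolated), via aryne 27 (not isolated), via aryl carbanion 28 (not isolated), via tetrahedral adduct 29 (not isolated)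
Conditions: 25 (1.3 equiv), NaH (1.3 equiv), THF, 0 °C; then 20, CsF (3 equiv), 18-crown-6, THF, 0 °C → rt; AcOH, −20 °C; pH 7 buffer
Reagents that add atoms: none
Why: Proposed new method: fluoride removes the silyl group of 20 and triflate leaves to give aryne 27 (triple bond C4a≡C8a of ring A), sodium alkoxide 26 adds through oxygen to C8a, and the aryl carbanion 28 left at C4a attacks the N-methoxy-N-methylamide carbonyl to give tetrahedral adduct 29, which releases the ketone only on acidic quench. The closest known reaction type is the fluoride-induced annulation of arynes with salicylate esters to xanthones (phenoxide addition, then intramolecular acyl capture); what is new is an aliphatic secondary alkoxide as the nucleophile and an amide as the acyl trap. Ring C (the pyranone) closes by a 6-exo-trig acyl addition of C4a onto C4, after the intermolecular O1–C8a bond formation. No stereocentre is created in the product: C2 comes unchanged from 25 because no bond to it is made or broken, and the C4 hemiaminal centre of 29 is erased on quench. The regioselectivity needed (oxygen to C8a, not C4a) is secured by the C5 OMOM group beside the triple bond, whose inductive withdrawal distorts the aryne so that the nucleophile attacks the distal carbon C8a and the negative charge develops at C4a next to oxygen, which should outweigh the mild steric bias of the primary alkyl chain at C8. Acyl capture should beat protonation of 28 because the medium is aprotic (NaH leaves no conjugate acid) and the trap sits in reach of a six-membered transition state, and the persistence of 29 keeps both a basic leaving group and the base-labile flavanone (retro-oxa-Michael racemisation at C2) out of the basic mixture.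

**Step 15**
Reactants: 30 (2S)-2-[3,4-bis(methoxymethoxy)phenyl]-7-methoxy-5-(methoxymethoxy)-8-[(2Z)-4-(methoxymethoxy)-3-methylbut-2-en-1-yl]-2,3-dihydro-4H-chromen-4-one
Product: 31 (2S)-2-(3,4-dihydroxyphenyl)-5-hydroxy-8-[(2Z)-4-hydroxy-3-methylbut-2-en-1-yl]-7-methoxy-2,3-dihydro-4H-chromen-4-one
Conditions: HCl (3 M) in MeOH, THF, 40 °C
Reagents that add atoms: none
Why: acid-catalysed acetal methanolysis should remove all four MOM groups (the peri-carbonyl C5 ether fastest, the allylic one slowest) as dimethoxymethane; no base is present, so the retro-oxa-Michael pathway that would racemise C2 is avoided, and the primary allylic alcohol is not prone to ionisation under these conditions.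

**Compound list**
1 | 5-methoxybenzene-1,3-diol | COc1cc(O)cc(O)c1 | starting material
2 | 3-methoxy-5-(methoxymethoxy)phenol | COCOc1cc(O)cc(OC)c1 | intermediate
3 | 3-methoxy-5-(methoxymethoxy)phenyl N-(propan-2-yl)carbamate | CC(C)NC(=O)Oc1cc(OC)cc(OCOC)c1 | intermediate
4 | 3-methoxy-5-(methoxymethoxy)phenyl N-(propan-2-yl)-N-(trimethylsilyl)carbamate | CC(C)N(C(=O)Oc1cc(OC)cc(OCOC)c1)[Si](C)(C)C | intermediate (not isolated)
5 | 2-lithio derivative of 4 (lithium between carbamate and OMOM) | CC(C)N(C(=O)Oc1cc(OC)cc(OCOC)c1[Li])[Si](C)(C)C | intermediate (not isolated)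
6 | 5-methoxy-3-(methoxymethoxy)-2-(trimethylsilyl)phenyl N-(propan-2-yl)-N-(trimethylsilyl)carbamate | CC(C)N(C(=O)Oc1cc(OC)cc(OCOC)c1[Si](C)(C)C)[Si](C)(C)C | intermediate (not isolated)
7 | 5-methoxy-3-(methoxymethoxy)-2-(trimethylsilyl)phenyl N-(propan-2-yl)carbamate | CC(C)NC(=O)Oc1cc(OC)cc(OCOC)c1[Si](C)(C)C | intermediate
8 | prop-2-yn-1-ol | C#CCO | starting material
9 | 4-methyl-2,5-dihydro-1,2-oxamagnesole (cyclic alkenylmagnesium alkoxide) | CC1=C[Mg]OC1 | intermediate (not isolated)
10 | (2Z)-3-iodo-2-methylprop-2-en-1-ol | I/C=C(/C)CO | intermediate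
11 | (1Z)-1-iodo-3-(methoxymethoxy)-2-methylprop-1-ene | I/C=C(/C)COCOC | intermediate
12 | [(1Z)-3-(methoxymethoxy)-2-methylprop-1-en-1-yl]lithium | [Li]/C=C(/C)COCOC | intermediate (not isolated)
13 | (2Z)-4-(methoxymethoxy)-3-methylbut-2-en-1-ol | OC/C=C(/C)COCOC | intermediate
14 | (2Z)-1-bromo-4-(methoxymethoxy)-3-methylbut-2-ene | BrC/C=C(/C)COCOC | intermediate
15 | 5-methoxy-3-(methoxymethoxy)-2-(trimethylsilyl)phenyl N-[tert-butyl(dimethyl)silyl]-N-(propan-2-yl)carbamate | CC(C)N(C(=O)Oc1cc(OC)cc(OCOC)c1[Si](C)(C)C)[Si](C)(C)C(C)(C)C | intermediate (not isolated)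
16 | 6-lithio derivative of 15 (lithium between carbamate and OMe) | CC(C)N(C(=O)Oc1c([Li])c(OC)cc(OCOC)c1[Si](C)(C)C)[Si](C)(C)C(C)(C)C | intermediate (not isolated)
17 | N-[tert-butyl(dimethyl)silyl] derivative of 18 | CC(C)N(C(=O)Oc1c(C/C=C(/C)COCOC)c(OC)cc(OCOC)c1[Si](C)(C)C)[Si](C)(C)C(C)(C)C | intermediate (not isolated)
18 | 3-methoxy-5-(methoxymethoxy)-2-[(2Z)-4-(methoxymethoxy)-3-methylbut-2-en-1-yl]-6-(trimethylsilyl)phenyl N-(propan-2-yl)carbamate | CC(C)NC(=O)Oc1c(C/C=C(/C)COCOC)c(OC)cc(OCOC)c1[Si](C)(C)C | intermediate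
19 | 3-methoxy-5-(methoxymethoxy)-2-[(2Z)-4-(methoxymethoxy)-3-methylbut-2-en-1-yl]-6-(trimethylsilyl)phenol | Oc1c(C/C=C(/C)COCOC)c(OC)cc(OCOC)c1[Si](C)(C)C | intermediate (not isolated)
20 | 3-methoxy-5-(methoxymethoxy)-2-[(2Z)-4-(methoxymethoxy)-3-methylbut-2-en-1-yl]-6-(trimethylsilyl)phenyl trifluoromethanesulfonate | O=S(=O)(Oc1c(C/C=C(/C)COCOC)c(OC)cc(OCOC)c1[Si](C)(C)C)C(F)(F)F | intermediate
21 | 1-(3,4-dihydroxyphenyl)ethan-1-one | CC(=O)c1ccc(O)c(O)c1 | starting material
22 | 1-[3,4-bis(methoxymethoxy)phenyl]ethan-1-one | CC(=O)c1ccc(OCOC)c(OCOC)c1 | intermediate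
23 | methyl 3-[3,4-bis(methoxymethoxy)phenyl]-3-oxopropanoate | COC(=O)CC(=O)c1ccc(OCOC)c(OCOC)c1 | intermediate
24 | methyl (3S)-3-[3,4-bis(methoxymethoxy)phenyl]-3-hydroxypropanoate | O[C@H](c1ccc(OCOC)c(OCOC)c1)CC(=O)OC | intermediate
25 | (3S)-3-[3,4-bis(methoxymethoxy)phenyl]-3-hydroxy-N-methoxy-N-methylpropanamide | O[C@H](c1ccc(OCOC)c(OCOC)c1)CC(=O)N(C)OC | intermediate
26 | sodium alkoxide of 25 | [Na+].[O-][C@H](c1ccc(OCOC)c(OCOC)c1)CC(=O)N(C)OC | intermediate (not isolated)
27 | 5-methoxy-3-(methoxymethoxy)-6-[(2Z)-4-(methoxymethoxy)-3-methylbut-2-en-1-yl]benzyne (triple bond C4a≡C8a) | COCOC1=CC(OC)=C(C/C=C(/C)COCOC)C#C1 | intermediate (not isolated)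
28 | sodium aryl carbanion: O-aryl ether of 25 at C8a with the negative charge at C4a | COc1cc(OCOC)[c-]c(O[C@H](c2ccc(OCOC)c(OCOC)c2)CC(=O)N(C)OC)c1C/C=C(/C)COCOC.[Na+] | intermediate (not isolated)
29 | sodium (2S)-4-[methoxy(methyl)amino]chroman-4-olate adduct (C4 configuration undefined) | COc1cc(OCOC)c2c(c1C/C=C(/C)COCOC)O[C@H](c1ccc(OCOC)c(OCOC)c1)CC2([O-])N(C)OC.[Na+] | intermediate (not isolated)
30 | (2S)-2-[3,4-bis(methoxymethoxy)phenyl]-7-methoxy-5-(methoxymethoxy)-8-[(2Z)-4-(methoxymethoxy)-3-methylbut-2-en-1-yl]-2,3-dihydro-4H-chromen-4-one | COc1cc(OCOC)c2c(c1C/C=C(/C)COCOC)O[C@H](c1ccc(OCOC)c(OCOC)c1)CC2=O | intermediate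
31 | (2S)-2-(3,4-dihydroxyphenyl)-5-hydroxy-8-[(2Z)-4-hydroxy-3-methylbut-2-en-1-yl]-7-methoxy-2,3-dihydro-4H-chromen-4-one | COc1cc(O)c2c(c1C/C=C(/C)CO)O[C@H](c1ccc(O)c(O)c1)CC2=O | target

**Totals**
Total step count: 15. Longest linear sequence: 8 steps (steps 4, 5, 6, 7, 8, 9, 14, 15).

**Steps most likely to fail**

Step 14 (proposed new method). The processes at risk are protonation of the aryl carbanion before acyl capture (leaving the open aryl ether), addition of the alkoxide at the wrong aryne carbon, and retro-aldol cleavage or β-elimination of the alkoxide. The fallback uses known chemistry, sets out from 23 and 20 and returns at 30. Compound 23 is reduced with the enantiomeric catalyst RuCl[(R,R)-TsDPEN](p-cymene) in HCO2H/Et3N to methyl (3R)-3-[3,4-bis(methoxymethoxy)phenyl]-3-hydroxypropanoate F1. Saponification (LiOH, THF/H2O) gives (3R)-3-[3,4-bis(methoxymethoxy)phenyl]-3-hydroxypropanoic acid F2. Compound 20, CsF and F2 in THF at 65 °C or above then undergo the known insertion of an aryne into the C–O bond of a carboxylic acid (carboxylate oxygen to C8a, acyl group to C4a, under the same orienting effect of the C5 oxygen). This should give (3R)-3-[3,4-bis(methoxymethoxy)phenyl]-3-hydroxy-1-{2-hydroxy-4-methoxy-6-(methoxymethoxy)-3-[(2Z)-4-(methoxymethoxy)-3-methylbut-2-en-1-yl]phenyl}propan-1-one F3. Intramolecular Mitsunobu etherification (PPh3, DIAD, THF, 0 °C) closes O1–C2 with inversion, (R) to (S), to give 30.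

Step 8. The processes at risk are incomplete or misdirected lithiation of the hindered N-silyl carbamate, γ-attack in the allylic substitution, and erosion of the Z geometry through an allylcopper intermediate. The fallback sets the alkene geometry on the arene by olefination instead of importing it; it sets out from 7 and returns at 18. Compound 7 is N-silylated with TBSOTf and lithiated as in step 8 (through 15 and 16), and the aryllithium is quenched with allyl bromide in the presence of CuBr·SMe2 to give the N-silyl intermediate 3-methoxy-5-(methoxymethoxy)-2-(prop-2-en-1-yl)-6-(trimethylsilyl)phenyl N-[tert-butyl(dimethyl)silyl]-N-(propan-2-yl)carbamate F4, which is not isolated. Methanolysis on work-up gives 3-methoxy-5-(methoxymethoxy)-2-(prop-2-en-1-yl)-6-(trimethylsilyl)phenyl N-(propan-2-yl)carbamate F5. Lemieux–Johnson cleavage (OsO4 cat., NaIO4, 2,6-lutidine, dioxane/H2O) gives the arylacetaldehyde 3-methoxy-5-(methoxymethoxy)-2-(2-oxoethyl)-6-(trimethylsilyl)phenyl N-(propan-2-yl)carbamate F6. Still–Gennari olefination with ethyl 2-[bis(2,2,2-trifluoroethoxy)phosphoryl]propanoate (KN(SiMe3)2, 18-crown-6, THF, −78 °C) should give the Z enoate ethyl (2Z)-4-{6-methoxy-4-(methoxymethoxy)-2-[(propan-2-ylcarbamoyl)oxy]-3-(trimethylsilyl)phenyl}-2-methylbut-2-enoate F7. Reduction with i-Bu2AlH (CH2Cl2, −78 °C) gives 2-[(2Z)-4-hydroxy-3-methylbut-2-en-1-yl]-3-methoxy-5-(methoxymethoxy)-6-(trimethylsilyl)phenyl N-(propan-2-yl)carbamate F8. Protection with MOMCl and i-Pr2NEt gives 18.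

Step 15. The processes at risk are ionisation or solvolysis of the allylic alcohol and acid-induced ring opening (loss of configuration at C2) during the longer exposure that the aliphatic MOM ether needs. The fallback replaces the single protic methanolysis by two chemoselective stages of different mechanism; it sets out from 30 and returns at 31. NaHSO4·SiO2 in CH2Cl2 at rt should cleave only the three phenolic MOM ethers, giving (2S)-2-(3,4-dihydroxyphenyl)-5-hydroxy-7-methoxy-8-[(2Z)-4-(methoxymethoxy)-3-methylbut-2-en-1-yl]-2,3-dihydro-4H-chromen-4-one F9. The remaining allylic MOM ether is then removed under aprotic conditions by thiol-assisted Lewis-acid transacetalisation (ZnBr2, n-PrSH, CH2Cl2, 0 °C) to give 31.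

**Further compounds**
F1 | step 14 | methyl (3R)-3-[3,4-bis(methoxymethoxy)phenyl]-3-hydroxypropanoate | O[C@@H](c1ccc(OCOC)c(OCOC)c1)CC(=O)OC
F2 | step 14 | (3R)-3-[3,4-bis(methoxymethoxy)phenyl]-3-hydroxypropanoic acid | O[C@@H](c1ccc(OCOC)c(OCOC)c1)CC(=O)O
F3 | step 14 | (3R)-3-[3,4-bis(methoxymethoxy)phenyl]-3-hydroxy-1-{2-hydroxy-4-methoxy-6-(methoxymethoxy)-3-[(2Z)-4-(methoxymethoxy)-3-methylbut-2-en-1-yl]phenyl}propan-1-one | COc1cc(OCOC)c(C(=O)C[C@@H](O)c2ccc(OCOC)c(OCOC)c2)c(O)c1C/C=C(/C)COCOC
F4 | step 8 | 3-methoxy-5-(methoxymethoxy)-2-(prop-2-en-1-yl)-6-(trimethylsilyl)phenyl N-[tert-butyl(dimethyl)silyl]-N-(propan-2-yl)carbamate | CC(C)N(C(=O)Oc1c(CC=C)c(OC)cc(OCOC)c1[Si](C)(C)C)[Si](C)(C)C(C)(C)C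
F5 | step 8 | 3-methoxy-5-(methoxymethoxy)-2-(prop-2-en-1-yl)-6-(trimethylsilyl)phenyl N-(propan-2-yl)carbamate | CC(C)NC(=O)Oc1c(CC=C)c(OC)cc(OCOC)c1[Si](C)(C)C
F6 | step 8 | 3-methoxy-5-(methoxymethoxy)-2-(2-oxoethyl)-6-(trimethylsilyl)phenyl N-(propan-2-yl)carbamate | CC(C)NC(=O)Oc1c(CC=O)c(OC)cc(OCOC)c1[Si](C)(C)C
F7 | step 8 | ethyl (2Z)-4-{6-methoxy-4-(methoxymethoxy)-2-[(propan-2-ylcarbamoyl)oxy]-3-(trimethylsilyl)phenyl}-2-methylbut-2-enoate | CC(C)NC(=O)Oc1c(C/C=C(/C)C(=O)OCC)c(OC)cc(OCOC)c1[Si](C)(C)C
F8 | step 8 | 2-[(2Z)-4-hydroxy-3-methylbut-2-en-1-yl]-3-methoxy-5-(methoxymethoxy)-6-(trimethylsilyl)phenyl N-(propan-2-yl)carbamate | CC(C)NC(=O)Oc1c(C/C=C(/C)CO)c(OC)cc(OCOC)c1[Si](C)(C)C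
F9 | step 15 | (2S)-2-(3,4-dihydroxyphenyl)-5-hydroxy-7-methoxy-8-[(2Z)-4-(methoxymethoxy)-3-methylbut-2-en-1-yl]-2,3-dihydro-4H-chromen-4-one | COc1cc(O)c2c(c1C/C=C(/C)COCOC)O[C@H](c1ccc(O)c(O)c1)CC2=O
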